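## Retrosynthetic overview

1. Target 18 ⇐ sulfone 15: the phenylsulfonyl group on C12 is removed last; it is the handle that made C12 nucleophilic.
2. Rings: 13 ⇐ acyclic tetraene 10 in one enantioselective proton-initiated cascade, ring A first (C4–C5), then ring B (C9–C10). The sulfone next to C13 stops the cascade at the bicycle.
3. Key C11–C12 bond: sulfone-stabilised allyl carbanion of 6 (a reversed-polarity prenyl unit) + (2E,6E)-farnesyl bromide 7, joining two allylic carbons that are both natively electrophilic.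
4. 6 ⇐ methyl 4-hydroxybenzoate 4 + chlorosulfone 3 (ortho C-allylation); 3 ⇐ isoprene + PhSO2Cl, which fixes the E-trisubstituted alkene.

Assumption: the target's ring-fusion centres are (4aR,8aR) (labdane C5/C10 both R), antipodal to the sclareolide series, so the decalin is made by asymmetric catalysis; sulfone intermediates are carried as both epimers at the sulfonyl carbon.

## Route

Step 1
Reactants: 1 isoprene; 2 benzenesulfonyl chloride
Product: 3 [(2E)-4-chloro-2-methylbut-2-en-1-yl]sulfonylbenzene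
Conditions: CuCl (5 mol%), Et3N·HCl (5 mol%), MeCN, 100 °C, sealed tube
Reagents that add atoms: none
Why: CuCl-catalysed atom-transfer 1,4-chlorosulfonylation of a diene, in which the sulfonyl radical adds to the methyl-bearing terminus (more substituted allyl radical) and chlorine is delivered to the far terminus, giving the more stable E-trisubstituted alkene.

Step 2
Reactants: 4 methyl 4-hydroxybenzoate; 3 [(2E)-4-chloro-2-methylbut-2-en-1-yl]sulfonylbenzene
Product: 6 methyl 4-hydroxy-3-[(2E)-3-methyl-4-(phenylsulfonyl)but-2-en-1-yl]benzoate, via sodium 4-(methoxycarbonyl)phenoxide 5 (not isolated)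
Conditions: NaH (1.0 equiv to 4), toluene, 0 → 25 °C; then 3 (0.8 equiv), NaI (10 mol%), 70 °C
Reagents that add atoms: none
Why: Ortho C-alkylation (SN2 at the primary allylic chloride) of a contact-ion-pair sodium phenoxide in a non-polar solvent, with the para position blocked, the alkene geometry retained and the α-sulfonyl protons untouched by the weakly basic phenoxide; the O-allyl ether is the expected by-product and the yield is moderate.

Step 3
Reactants: 6 methyl 4-hydroxy-3-[(2E)-3-methyl-4-(phenylsulfonyl)but-2-en-1-yl]benzoate; 7 (2E,6E)-farnesyl bromide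
Product: 10 methyl 4-acetoxy-3-[(2E,6E,10E)-3,7,11,15-tetramethyl-4-(phenylsulfonyl)hexadeca-2,6,10,14-tetraen-1-yl]benzoate (racemic at the sulfonyl carbon), via dilithium phenoxide sulfonyl carbanion 8 (not isolated), via lithium phenoxide of the alkylated sulfone 9 (not isolated)
Conditions: LiN(iPr)2 (2.05 equiv), THF, −78 °C; 7 (1.0 equiv), −78 → −30 °C; then Ac2O (1.5 equiv), −30 → 0 °C
Reagents that add atoms: acetic anhydride, CC(=O)OC(C)=O
Why: Alkylation of a sulfone-stabilised allyl carbanion (Julia/Biellmann-type coupling), in which the dianion reacts at its more basic carbon α to sulfur with the primary allylic bromide by SN2, keeping all E-alkenes, and the phenoxide is then O-acetylated in the same flask; the new sulfonyl stereocentre is racemic and is erased in step 6.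

Step 4
Reactants: 10 methyl 4-acetoxy-3-[(2E,6E,10E)-3,7,11,15-tetramethyl-4-(phenylsulfonyl)hexadeca-2,6,10,14-tetraen-1-yl]benzoate
Product: 13 methyl 4-acetoxy-3-[(2E)-3-methyl-4-(phenylsulfonyl)-5-[(4aR,8aR)-2,5,5,8a-tetramethyl-3,4,4a,5,6,7,8,8a-octahydronaphthalen-1-yl]pent-2-en-1-yl]benzoate (both sulfone epimers), via exocyclic 8(17)-alkene isomer 11 (not isolated), via ring-trisubstituted 7-alkene isomer 12 (not isolated)
Conditions: chiral imidodiphosphorimidate (IDPi) Brønsted acid (5 mol%; the catalyst that turns homofarnesol into ambrox, used as whichever enantiomer delivers the (4aR,8aR) decalin), (CF3)3COH, −20 °C; then CF3SO3H (10 mol%), CH2Cl2, 0 °C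
Reagents that add atoms: none
Why: Proposed new method: an enantioselective proton-initiated polyene bicyclization through a chair–chair (Stork–Eschenmoser) fold, in which the confined acid protonates only the terminal isopropylidene, ring-A closure sets C5 and ring-B closure sets C10 and the trans fusion, the C13=C14 alkene stays out because its attack on the C8 cation would place a cation at C13 beside the sulfonyl carbon, and the C8 cation can only lose a proton to give alkene isomers that the second acid equilibrates to the tetrasubstituted C8=C9 alkene; the closest known reactions are the IDPi-catalysed cyclization of homofarnesol to ambrox (hydroxyl-terminated) and the acid equilibration that converts sclareolide into its C8=C9 unsaturated ester.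

Step 5
Reactants: 13 methyl 4-acetoxy-3-[(2E)-3-methyl-4-(phenylsulfonyl)-5-[(4aR,8aR)-2,5,5,8a-tetramethyl-3,4,4a,5,6,7,8,8a-octahydronaphthalen-1-yl]pent-2-en-1-yl]benzoate
Product: 15 4-hydroxy-3-[(2E)-3-methyl-4-(phenylsulfonyl)-5-[(4aR,8aR)-2,5,5,8a-tetramethyl-3,4,4a,5,6,7,8,8a-octahydronaphthalen-1-yl]pent-2-en-1-yl]benzoic acid (both sulfone epimers), via dipotassium carboxylate phenoxide salt 14 (not isolated)
Conditions: KOH (6 equiv), THF/MeOH/H2O 3:1:1, 50 °C; then 1 M HCl
Reagents that add atoms: potassium hydroxide, [K+].[OH-]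
Why: Saponification cleaves the methyl ester and the aryl acetate together, while the hindered tertiary α-sulfonyl C–H is not acidic enough for aqueous hydroxide to move the allylic alkene.

Step 6
Reactants: 15 4-hydroxy-3-[(2E)-3-methyl-4-(phenylsulfonyl)-5-[(4aR,8aR)-2,5,5,8a-tetramethyl-3,4,4a,5,6,7,8,8a-octahydronaphthalen-1-yl]pent-2-en-1-yl]benzoic acid
Product: 18 4-hydroxy-3-[(2E)-3-methyl-5-[(4aR,8aR)-2,5,5,8a-tetramethyl-3,4,4a,5,6,7,8,8a-octahydronaphthalen-1-yl]pent-2-en-1-yl]benzoic acid, via dilithium salt of the sulfone acid 16 (not isolated), via dilithium salt of the target 17 (not isolated)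
Conditions: PdCl2[Ph2P(CH2)3PPh2] (5 mol%), LiBHEt3 (4.5 equiv), THF, 0 °C; then 1 M HCl
Reagents that add atoms: none
Why: Reductive desulfonylation of an allylic sulfone catalysed by PdCl2[Ph2P(CH2)3PPh2], in which the first two equivalents of hydride convert 15 into its dilithium carboxylate phenoxide (inert to the borohydride at 0 °C), zerovalent palladium ionises the C–S bond to a π-allyl complex, and hydride returns to the former sulfonyl carbon so the C13=C14 alkene keeps its position and E geometry (the behaviour known for allylic sulfones in polyprenyl chains).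

## Compound list

1 | isoprene | C=CC(C)=C | starting material
2 | benzenesulfonyl chloride | O=S(=O)(Cl)c1ccccc1 | starting material
3 | [(2E)-4-chloro-2-methylbut-2-en-1-yl]sulfonylbenzene | O=S(=O)(C/C(C)=C/CCl)c1ccccc1 | intermediate
4 | methyl 4-hydroxybenzoate | COC(=O)c1ccc(O)cc1 | starting material
5 | sodium 4-(methoxycarbonyl)phenoxide | COC(=O)c1ccc([O-])cc1.[Na+] | intermediate (not isolated)
6 | methyl 4-hydroxy-3-[(2E)-3-methyl-4-(phenylsulfonyl)but-2-en-1-yl]benzoate | COC(=O)c1ccc(O)c(C/C=C(\C)CS(=O)(=O)c2ccccc2)c1 | intermediate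
7 | (2E,6E)-farnesyl bromide | CC(C)=CCC/C(C)=C/CC/C(C)=C/CBr | starting material
8 | dilithium salt of 6 (phenoxide and α-sulfonyl allyl carbanion) | COC(=O)c1ccc([O-])c(C/C=C(\C)[CH-]S(=O)(=O)c2ccccc2)c1.[Li+].[Li+] | intermediate (not isolated)
9 | lithium phenoxide of the farnesylated sulfone | COC(=O)c1ccc([O-])c(C/C=C(\C)C(C/C=C(\C)CC/C=C(\C)CCC=C(C)C)S(=O)(=O)c2ccccc2)c1.[Li+] | intermediate (not isolated)
10 | methyl 4-acetoxy-3-[(2E,6E,10E)-3,7,11,15-tetramethyl-4-(phenylsulfonyl)hexadeca-2,6,10,14-tetraen-1-yl]benzoate (racemic at the sulfonyl carbon) | COC(=O)c1ccc(OC(C)=O)c(C/C=C(\C)C(C/C=C(\C)CC/C=C(\C)CCC=C(C)C)S(=O)(=O)c2ccccc2)c1 | intermediate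
11 | methyl 4-acetoxy-3-[(2E)-3-methyl-4-(phenylsulfonyl)-5-[(1R,4aR,8aR)-5,5,8a-trimethyl-2-methylidenedecahydronaphthalen-1-yl]pent-2-en-1-yl]benzoate | C=C1CC[C@@H]2C(C)(C)CCC[C@@]2(C)[C@@H]1CC(/C(C)=C/Cc1cc(C(=O)OC)ccc1OC(C)=O)S(=O)(=O)c1ccccc1 | intermediate (not isolated)
12 | methyl 4-acetoxy-3-[(2E)-3-methyl-4-(phenylsulfonyl)-5-[(1R,4aR,8aR)-2,5,5,8a-tetramethyl-1,4,4a,5,6,7,8,8a-octahydronaphthalen-1-yl]pent-2-en-1-yl]benzoate | CC1=CC[C@@H]2C(C)(C)CCC[C@@]2(C)[C@@H]1CC(/C(C)=C/Cc1cc(C(=O)OC)ccc1OC(C)=O)S(=O)(=O)c1ccccc1 | intermediate (not isolated)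
13 | methyl 4-acetoxy-3-[(2E)-3-methyl-4-(phenylsulfonyl)-5-[(4aR,8aR)-2,5,5,8a-tetramethyl-3,4,4a,5,6,7,8,8a-octahydronaphthalen-1-yl]pent-2-en-1-yl]benzoate (both sulfone epimers) | CC1=C(CC(/C(C)=C/Cc2cc(C(=O)OC)ccc2OC(C)=O)S(=O)(=O)c2ccccc2)[C@]2(C)CCCC(C)(C)[C@H]2CC1 | intermediate
14 | dipotassium salt (carboxylate and phenoxide) of 15 | CC1=C(CC(/C(C)=C/Cc2cc(C(=O)[O-])ccc2[O-])S(=O)(=O)c2ccccc2)[C@]2(C)CCCC(C)(C)[C@H]2CC1.[K+].[K+] | intermediate (not isolated)
15 | 4-hydroxy-3-[(2E)-3-methyl-4-(phenylsulfonyl)-5-[(4aR,8aR)-2,5,5,8a-tetramethyl-3,4,4a,5,6,7,8,8a-octahydronaphthalen-1-yl]pent-2-en-1-yl]benzoic acid (both sulfone epimers) | CC1=C(CC(/C(C)=C/Cc2cc(C(=O)O)ccc2O)S(=O)(=O)c2ccccc2)[C@]2(C)CCCC(C)(C)[C@H]2CC1 | intermediate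
16 | dilithium salt (carboxylate and phenoxide) of 15 | CC1=C(CC(/C(C)=C/Cc2cc(C(=O)[O-])ccc2[O-])S(=O)(=O)c2ccccc2)[C@]2(C)CCCC(C)(C)[C@H]2CC1.[Li+].[Li+] | intermediate (not isolated)
17 | dilithium salt (carboxylate and phenoxide) of 18 | CC1=C(CC/C(C)=C/Cc2cc(C(=O)[O-])ccc2[O-])[C@]2(C)CCCC(C)(C)[C@H]2CC1.[Li+].[Li+] | intermediate (not isolated)
18 | 4-hydroxy-3-[(2E)-3-methyl-5-[(4aR,8aR)-2,5,5,8a-tetramethyl-3,4,4a,5,6,7,8,8a-octahydronaphthalen-1-yl]pent-2-en-1-yl]benzoic acid | CC1=C(CC/C(C)=C/Cc2cc(C(=O)O)ccc2O)[C@]2(C)CCCC(C)(C)[C@H]2CC1 | target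

## Step count and risks

Total steps: 6. Longest linear sequence: 6 (1 + 2 → 3 → 6 → 10 → 13 → 15 → 18); 4 and 7 enter convergently.

**Step 4 (most likely to fail).** The asymmetric cascade has no hydroxyl terminator, so enantioselectivity is unproven. The ring alkene may also settle as a C8=C9 / C7=C8 mixture. Fallback, setting out from 10 and returning at 18: cyclize 10 with an achiral acid (SnCl4 in CH2Cl2 at −78 °C, then the same CF3SO3H equilibration) to the racemic cyclized sulfone F1. Carry it through the hydrolysis and desulfonylation of steps 5 and 6 as the racemic hydroxy acid sulfone F2 and the racemic acid F3. Resolve F3 by crystallising the 1-phenylethylammonium salt of the (4aR,8aR) acid F4 (amine enantiomer chosen so that this salt is the less soluble one, with chiral-phase chromatography as back-up). Acidification of F4 gives 18. The same salt crystallisation also raises the enantiomeric ratio of material from the catalytic route.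

**Step 2.** The ester-deactivated phenoxide may give mainly O-allylation or react sluggishly. Fallback, setting out from 4 and returning at 6: iodinate 4 ortho to the hydroxyl (ICl, AcOH) to methyl 4-hydroxy-3-iodobenzoate F5. Borylate it (bis(pinacolato)diboron, PdCl2[Fe(C5H4PPh2)2], KOAc, dioxane, 80 °C) to methyl 4-hydroxy-3-(4,4,5,5-tetramethyl-1,3,2-dioxaborolan-2-yl)benzoate F6. Couple F6 with allylic chloride 3 under Suzuki–Miyaura conditions (Pd(PPh3)4, K2CO3, THF/H2O, 50 °C), which attacks the unsubstituted allyl terminus and gives 6.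

**Step 6.** Both termini of the π-allyl intermediate are secondary, so the hydride may be delivered to the wrong one, or the dilithium salt may react poorly. Fallback, setting out from 13 and returning at 18: desulfonylate 13 by single-electron reduction (SmI2, HMPA, THF/MeOH, −20 °C) to the sulfone-free diester methyl 4-acetoxy-3-[(2E)-3-methyl-5-[(4aR,8aR)-2,5,5,8a-tetramethyl-3,4,4a,5,6,7,8,8a-octahydronaphthalen-1-yl]pent-2-en-1-yl]benzoate F7. Remove any alkene-position isomers at this neutral stage on AgNO3-impregnated silica. Saponify both esters with LiOH·H2O (THF/MeOH/H2O, 45 °C), which passes through the dilithium salt 17, and acidify with 1 M HCl to reach 18.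

## Further compounds

F1 | step 4 | racemate of 13 (1:1 mixture of the (4aR,8aR) and (4aS,8aS) forms, both sulfone epimers) | CC1=C(CC(/C(C)=C/Cc2cc(C(=O)OC)ccc2OC(C)=O)S(=O)(=O)c2ccccc2)[C@]2(C)CCCC(C)(C)[C@H]2CC1.CC1=C(CC(/C(C)=C/Cc2cc(C(=O)OC)ccc2OC(C)=O)S(=O)(=O)c2ccccc2)[C@@]2(C)CCCC(C)(C)[C@@H]2CC1
F2 | step 4 | racemate of 15 (1:1 mixture of the (4aR,8aR) and (4aS,8aS) forms, both sulfone epimers) | CC1=C(CC(/C(C)=C/Cc2cc(C(=O)O)ccc2O)S(=O)(=O)c2ccccc2)[C@]2(C)CCCC(C)(C)[C@H]2CC1.CC1=C(CC(/C(C)=C/Cc2cc(C(=O)O)ccc2O)S(=O)(=O)c2ccccc2)[C@@]2(C)CCCC(C)(C)[C@@H]2CC1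
F3 | step 4 | racemate of 18 (1:1 mixture of the (4aR,8aR) and (4aS,8aS) acids) | CC1=C(CC/C(C)=C/Cc2cc(C(=O)O)ccc2O)[C@]2(C)CCCC(C)(C)[C@H]2CC1.CC1=C(CC/C(C)=C/Cc2cc(C(=O)O)ccc2O)[C@@]2(C)CCCC(C)(C)[C@@H]2CC1
F4 | step 4 | 1-phenylethylammonium salt of the (4aR,8aR) acid 18 (hand of the amine not drawn) | CC([NH3+])c1ccccc1.CC1=C(CC/C(C)=C/Cc2cc(C(=O)[O-])ccc2O)[C@]2(C)CCCC(C)(C)[C@H]2CC1
F5 | step 2 | methyl 4-hydroxy-3-iodobenzoate | COC(=O)c1ccc(O)c(I)c1
F6 | step 2 | methyl 4-hydroxy-3-(4,4,5,5-tetramethyl-1,3,2-dioxaborolan-2-yl)benzoate | COC(=O)c1ccc(O)c(B2OC(C)(C)C(C)(C)O2)c1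
F7 | step 6 | methyl 4-acetoxy-3-[(2E)-3-methyl-5-[(4aR,8aR)-2,5,5,8a-tetramethyl-3,4,4a,5,6,7,8,8a-octahydronaphthalen-1-yl]pent-2-en-1-yl]benzoate | CC1=C(CC/C(C)=C/Cc2cc(C(=O)OC)ccc2OC(C)=O)[C@]2(C)CCCC(C)(C)[C@H]2CC1
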